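Everything rests on closing two bonds of an all-adjacent trisubstituted cyclohexane in one flask: C6–C7 of the seven-membered ring and C4–C10 of the cyclobutane (longipinane numbering). The precursor carries a mesylate at C4, an isopropenyl group at C5 and a 3-oxopent-4-yn-2-yl chain at C11. Hydrogen-atom transfer to the isopropenyl group gives the tertiary C6 radical, which adds to the ynone terminus C7. The resulting cycloheptenone can enolise only at C10, held next to C4 across the C5–C11 ring fusion, and base closes the four-membered ring by displacing the mesylate. The step exploits the C9 carbonyl twice, as radical acceptor and as enolate source.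

Key step: step 8

Remark: longipinane numbering is used throughout (C1 ring ketone carbon, C2 CH2, C3 CHMe, C4 and C11 bridgeheads, C5 and C10 one-carbon bridges, C6 CMe2, C7 and C9 ester-bearing carbons, C8 CH2); "3-demethyl" means that the C3 methyl group is still missing.

Step 1
Reactants: 1 1,4-dioxaspiro[4.5]dec-6-en-8-one
Product: 2 7-iodo-1,4-dioxaspiro[4.5]dec-6-en-8-one
Conditions: I2, pyridine, CH2Cl2, 0 → 25 °C
Reagents that add atoms: iodine, II
Why: α-Iodination of the enone by pyridine conjugate addition, iodination of the enolate and elimination should give the 2-iodoenone; no stereocenter is formed.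

Step 2
Reactants: 2 7-iodo-1,4-dioxaspiro[4.5]dec-6-en-8-one
Product: 3 (8S)-7-iodo-1,4-dioxaspiro[4.5]dec-6-en-8-ol
Conditions: (R)-1-methyl-3,3-diphenyltetrahydro-1H,3H-pyrrolo[1,2-c][1,3,2]oxazaborole (10 mol%), BH3·SMe2, THF, −20 °C
Reagents that add atoms: none
Why: Corey–Bakshi–Shibata reduction, in which the iodoalkene arm acts as the large group, should set the (8S)-carbinol that later controls every ring stereocenter.

Step 3
Reactants: 3 (8S)-7-iodo-1,4-dioxaspiro[4.5]dec-6-en-8-ol
Product: 4 2-[(6R)-7-iodo-1,4-dioxaspiro[4.5]dec-7-en-6-yl]-N,N-dimethylpropanamide (both epimers at the amide α-carbon)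
Conditions: EtC(OMe)2NMe2, xylenes, 140 °C (MeOH distilled off)
Reagents that add atoms: 1,1-dimethoxy-N,N-dimethylpropan-1-amine, CCC(OC)(OC)N(C)C
Why: Eschenmoser–Claisen [3,3] rearrangement should transfer the C8–O chirality suprafacially to the new C6–C bond (C11 of the target), while the epimeric amide α-carbon (future C10) is levelled in step 8.

Step 4
Reactants: 4 2-[(6R)-7-iodo-1,4-dioxaspiro[4.5]dec-7-en-6-yl]-N,N-dimethylpropanamide
Product: 6 2-[(6S)-7-(2-hydroxypropan-2-yl)-1,4-dioxaspiro[4.5]dec-7-en-6-yl]-N,N-dimethylpropanamide, via alkenylmagnesium chloride 5 (not isolated)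
Conditions: i-PrMgCl·LiCl, THF, −20 °C; then acetone, LaCl3·2LiCl, 0 °C; aq NH4Cl
Reagents that add atoms: acetone, CC(C)=O
Why: Iodine–magnesium exchange with the turbo Grignard reagent followed by 1,2-addition to acetone should install the future C6 carbon as a tertiary carbinol without touching the tertiary amide.

Step 5
Reactants: 6 2-[(6S)-7-(2-hydroxypropan-2-yl)-1,4-dioxaspiro[4.5]dec-7-en-6-yl]-N,N-dimethylpropanamide
Product: 8 2-[(6R,7R,8R)-8-hydroxy-7-(2-hydroxypropan-2-yl)-1,4-dioxaspiro[4.5]decan-6-yl]-N,N-dimethylpropanamide, via cyclic alkoxyborane 7 (not isolated)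
Conditions: BH3·SMe2, THF, 0 °C; then NaBO3·4H2O, H2O, 25 °C
Reagents that add atoms: sodium perborate tetrahydrate, [Na+].[O-]OB=O.O.O.O.O
Why: Hydroboration–oxidation, expected to be faster at 0 °C than borane reduction of the hindered tertiary amide, should add H (to C7) and OH (to C8) syn to each other and anti to the pseudoaxial C6 side chain, which sets the C7 substituent cis to the side chain and the C8 hydroxyl trans to both.

Step 6
Reactants: 8 2-[(6R,7R,8R)-8-hydroxy-7-(2-hydroxypropan-2-yl)-1,4-dioxaspiro[4.5]decan-6-yl]-N,N-dimethylpropanamide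
Product: 10 (6R,7S,8R)-6-[1-(dimethylamino)-1-oxopropan-2-yl]-7-(prop-1-en-2-yl)-1,4-dioxaspiro[4.5]decan-8-yl methanesulfonate, via secondary mesylate 9 (not isolated)
Conditions: MsCl, pyridine, CH2Cl2, 0 °C; then Burgess reagent (methyl N-(triethylammoniosulfonyl)carbamate), PhMe, 60 °C
Reagents that add atoms: methanesulfonyl chloride, CS(=O)(=O)Cl
Why: Selective sulfonylation of the secondary alcohol followed by Burgess syn-dehydration of the tertiary carbinol should give the isopropenyl group, because six methyl hydrogens compete with one hindered ring hydrogen (C7–H), and the configuration at C8 is retained.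

Step 7
Reactants: 10 (6R,7S,8R)-6-[1-(dimethylamino)-1-oxopropan-2-yl]-7-(prop-1-en-2-yl)-1,4-dioxaspiro[4.5]decan-8-yl methanesulfonate
Product: 12 (6R,7S,8R)-6-(3-oxopent-4-yn-2-yl)-7-(prop-1-en-2-yl)-1,4-dioxaspiro[4.5]decan-8-yl methanesulfonate, via silyl ynone 11 (not isolated)
Conditions: LiC≡CSiMe3, BF3·OEt2, THF, −78 °C; then Bu4NF, AcOH, THF, 0 °C
Reagents that add atoms: lithium (trimethylsilyl)acetylide, [Li]C#C[Si](C)(C)C
Why: Boron-trifluoride-mediated acylation of the alkynyl borate by the tertiary amide should stop at the tetrahedral adduct and give the ynone on work-up, and buffered fluoride should remove the silyl group without conjugate addition.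

Step 8
Reactants: 12 (6R,7S,8R)-6-(3-oxopent-4-yn-2-yl)-7-(prop-1-en-2-yl)-1,4-dioxaspiro[4.5]decan-8-yl methanesulfonate
Product: 14 (4S,5S,10R,11R)-3-demethyllongipin-7-ene-1,9-dione 1-(ethylene acetal), via cycloheptenone mesylate 13 (not isolated)
Conditions: Fe(acac)3 (30 mol%), PhSiH3, EtOH, 60 °C; volatiles removed and THF added in the same flask; then KN(SiMe3)2, −78 → 25 °C
Reagents that add atoms: none
Why: Hydrogen-atom transfer from an iron hydride to the isopropenyl group should give the tertiary C6 radical, which adds to the alkyne terminus C7 in a 7-endo-dig closure (closest known type: iron-catalysed reductive coupling of olefins with acceptors by hydrogen-atom transfer, and Giese additions to alkynones), and the vinyl radical is reduced and protonated to the cis-enone 13. That cross-conjugated cycloheptenone has one enolisable carbon, C10, so the base gives a single dienolate that displaces the C4 mesylate in a 4-exo-tet alkylation (closest known type: intramolecular ketone alkylations that close the cyclobutane of bicyclo[3.1.1]heptanones). C10 becomes quaternary with its configuration dictated by the cis-fused seven-membered ring that carries the enolate, so both C10 epimers of 12 converge, and C4 is set by SN2 inversion of the mesylate placed trans to the C5 and C11 substituents in step 5. The radical stage needs attack at the alkyne terminus and not 6-exo attack at the carbonyl-bearing carbon, which the polarity of the nucleophilic tertiary radical should secure. The polar stage needs C-alkylation, which is expected because O-alkylation would create a strained bridgehead enol ether, and substitution must outrun elimination at C4, which the enforced proximity of C10 to the rear of the C4–O bond should favour.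

Step 9
Reactants: 14 (4S,5S,10R,11R)-3-demethyllongipin-7-ene-1,9-dione 1-(ethylene acetal)
Product: 16 (4S,5S,7R,10R,11R)-7-hydroxy-3-demethyllongipinane-1,9-dione 1-(ethylene acetal), via pinacol boronate 15 (not isolated)
Conditions: CuCl (5 mol%), NaOt-Bu, (R)-1-[(SP)-2-(diphenylphosphino)ferrocenyl]ethyldicyclohexylphosphine, B2pin2, MeOH, THF, 25 °C; then NaBO3·4H2O, THF/H2O
Reagents that add atoms: sodium perborate tetrahydrate, [Na+].[O-]OB=O.O.O.O.O
Why: Copper-catalysed asymmetric conjugate borylation and stereoretentive oxidation should set C7 (oxygen on the face turned toward C4) under ligand control, since the two enone faces differ only remotely (C1 acetal against C3 methylene); the enantiomeric ligand is used should the sense prove opposite.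

Step 10
Reactants: 16 (4S,5S,7R,10R,11R)-7-hydroxy-3-demethyllongipinane-1,9-dione 1-(ethylene acetal)
Product: 17 (4S,5S,7R,9R,10R,11R)-7,9-dihydroxy-3-demethyllongipinan-1-one ethylene acetal
Conditions: Me4NBH(OAc)3, MeCN/AcOH, −30 °C
Reagents that add atoms: none
Why: Evans–Saksena reduction delivers hydride intramolecularly from the C7 alkoxyborohydride to the same face of the C9 carbonyl and should give the 1,3-anti diol.

Step 11
Reactants: 17 (4S,5S,7R,9R,10R,11R)-7,9-dihydroxy-3-demethyllongipinan-1-one ethylene acetal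
Product: 18 (4S,5S,7R,9R,10R,11R)-7,9-bis(angeloyloxy)-3-demethyllongipinan-1-one ethylene acetal
Conditions: LiN(SiMe3)2, THF, −78 °C; then angelic anhydride, −78 → 0 °C; aq NH4Cl
Reagents that add atoms: angelic anhydride, C/C=C(/C)C(=O)OC(=O)/C(C)=C\C
Why: Acylation of the two hindered lithium alkoxides by the anhydride, without nucleophilic catalyst, should keep the (Z) geometry of both esters.

Step 12
Reactants: 18 (4S,5S,7R,9R,10R,11R)-7,9-bis(angeloyloxy)-3-demethyllongipinan-1-one ethylene acetal
Product: 19 (4S,5S,7R,9R,10R,11R)-7,9-bis(angeloyloxy)-3-demethyllongipinan-1-one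
Conditions: 1 M HCl, THF, 25 °C
Reagents that add atoms: water, O
Why: Acid hydrolysis of the dioxolane should free the C1 ketone while the esters survive.

Step 13
Reactants: 19 (4S,5S,7R,9R,10R,11R)-7,9-bis(angeloyloxy)-3-demethyllongipinan-1-one
Product: 20 (4S,5S,7R,9R,10R,11R)-7,9-bis(angeloyloxy)-3-demethyllongipin-2-en-1-one
Conditions: 2-iodoxybenzoic acid (IBX), DMSO, 70 °C
Reagents that add atoms: none
Why: IBX dehydrogenation of the ketone can only engage C2, because the other α-carbon (C11) is a bridgehead, and should give the verbenone-type enone.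

Step 14
Reactants: 20 (4S,5S,7R,9R,10R,11R)-7,9-bis(angeloyloxy)-3-demethyllongipin-2-en-1-one
Product: 21 (3R,4S,5S,7R,9R,10R,11R)-7,9-bis(angeloyloxy)longipinan-1-one (target)
Conditions: Me2CuLi, Et2O, −78 °C; aq NH4Cl
Reagents that add atoms: lithium dimethylcuprate, [Li+].C[Cu-]C
Why: Cuprate conjugate addition should occur anti to the C10 bridge, whose methyl group shields one enone face (as in additions to apoverbenone), placing the C3 methyl on the C5 side, and the β-substituted angelates are far poorer acceptors.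

Compound list
1 | 1,4-dioxaspiro[4.5]dec-6-en-8-one | O=C1C=CC2(CC1)OCCO2 | starting material
2 | 7-iodo-1,4-dioxaspiro[4.5]dec-6-en-8-one | O=C1C(I)=CC2(CC1)OCCO2 | intermediate
3 | (8S)-7-iodo-1,4-dioxaspiro[4.5]dec-6-en-8-ol | O[C@@H]1C(I)=CC2(CC1)OCCO2 | intermediate
4 | 2-[(6R)-7-iodo-1,4-dioxaspiro[4.5]dec-7-en-6-yl]-N,N-dimethylpropanamide (both epimers at the amide α-carbon) | CC(C(=O)N(C)C)[C@H]1C(I)=CCCC12OCCO2 | intermediate
5 | alkenylmagnesium chloride from 4 (MgCl in place of iodine) | CC(C(=O)N(C)C)[C@H]1C([Mg]Cl)=CCCC12OCCO2 | intermediate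
6 | 2-[(6S)-7-(2-hydroxypropan-2-yl)-1,4-dioxaspiro[4.5]dec-7-en-6-yl]-N,N-dimethylpropanamide | CC(C(=O)N(C)C)[C@H]1C(C(C)(C)O)=CCCC12OCCO2 | intermediate
7 | cyclic alkoxyborane from 6 (1,2-oxaborolane joining the carbinol oxygen and C8) | CC(C(=O)N(C)C)[C@H]1[C@H]3C(C)(C)OB[C@@H]3CCC12OCCO2 | intermediate
8 | 2-[(6R,7R,8R)-8-hydroxy-7-(2-hydroxypropan-2-yl)-1,4-dioxaspiro[4.5]decan-6-yl]-N,N-dimethylpropanamide | CC(C(=O)N(C)C)[C@H]1[C@@H](C(C)(C)O)[C@H](O)CCC12OCCO2 | intermediate
9 | 8-O-methanesulfonate of 8 (tertiary alcohol free) | CC(C(=O)N(C)C)[C@H]1[C@@H](C(C)(C)O)[C@H](OS(C)(=O)=O)CCC12OCCO2 | intermediate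
10 | (6R,7S,8R)-6-[1-(dimethylamino)-1-oxopropan-2-yl]-7-(prop-1-en-2-yl)-1,4-dioxaspiro[4.5]decan-8-yl methanesulfonate | CC(C(=O)N(C)C)[C@H]1[C@@H](C(C)=C)[C@H](OS(C)(=O)=O)CCC12OCCO2 | intermediate
11 | trimethylsilyl ynone from 10 (C≡C–SiMe3 in place of NMe2) | CC(C(=O)C#C[Si](C)(C)C)[C@H]1[C@@H](C(C)=C)[C@H](OS(C)(=O)=O)CCC12OCCO2 | intermediate
12 | (6R,7S,8R)-6-(3-oxopent-4-yn-2-yl)-7-(prop-1-en-2-yl)-1,4-dioxaspiro[4.5]decan-8-yl methanesulfonate | CC(C(=O)C#C)[C@H]1[C@@H](C(C)=C)[C@H](OS(C)(=O)=O)CCC12OCCO2 | intermediate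
13 | (4R,5S,11R)-4-(methanesulfonyloxy)-3-demethyl-4,10-secolongipin-7-ene-1,9-dione 1-(ethylene acetal) (cis-fused cycloheptenone, both C10 epimers) | CC1C(=O)C=CC(C)(C)[C@H]2[C@H](OS(C)(=O)=O)CCC3(OCCO3)[C@@H]12 | intermediate
14 | (4S,5S,10R,11R)-3-demethyllongipin-7-ene-1,9-dione 1-(ethylene acetal) | C[C@@]12C(=O)C=CC(C)(C)[C@H]3[C@@H]1CCC4(OCCO4)[C@@H]23 | intermediate
15 | (4S,5S,7R,10R,11R)-7-(pinacolboryl)-3-demethyllongipinane-1,9-dione 1-(ethylene acetal) | C[C@@]12C(=O)C[C@@H](B3OC(C)(C)C(C)(C)O3)C(C)(C)[C@H]4[C@@H]1CCC5(OCCO5)[C@@H]24 | intermediate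
16 | (4S,5S,7R,10R,11R)-7-hydroxy-3-demethyllongipinane-1,9-dione 1-(ethylene acetal) | C[C@@]12C(=O)C[C@@H](O)C(C)(C)[C@H]3[C@@H]1CCC4(OCCO4)[C@@H]23 | intermediate
17 | (4S,5S,7R,9R,10R,11R)-7,9-dihydroxy-3-demethyllongipinan-1-one ethylene acetal | C[C@@]12[C@H](O)C[C@@H](O)C(C)(C)[C@H]3[C@@H]1CCC4(OCCO4)[C@@H]23 | intermediate
18 | (4S,5S,7R,9R,10R,11R)-7,9-bis(angeloyloxy)-3-demethyllongipinan-1-one ethylene acetal | C[C@@]12[C@H](OC(=O)/C(C)=C\C)C[C@@H](OC(=O)/C(C)=C\C)C(C)(C)[C@H]3[C@@H]1CCC4(OCCO4)[C@@H]23 | intermediate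
19 | (4S,5S,7R,9R,10R,11R)-7,9-bis(angeloyloxy)-3-demethyllongipinan-1-one | C[C@@]12[C@H](OC(=O)/C(C)=C\C)C[C@@H](OC(=O)/C(C)=C\C)C(C)(C)[C@H]3[C@@H]1CCC(=O)[C@@H]23 | intermediate
20 | (4S,5S,7R,9R,10R,11R)-7,9-bis(angeloyloxy)-3-demethyllongipin-2-en-1-one | C[C@@]12[C@H](OC(=O)/C(C)=C\C)C[C@@H](OC(=O)/C(C)=C\C)C(C)(C)[C@H]3[C@@H]1C=CC(=O)[C@@H]23 | intermediate
21 | (3R,4S,5S,7R,9R,10R,11R)-7,9-bis(angeloyloxy)longipinan-1-one (CNP0283599.1) | C[C@@]12[C@H](OC(=O)/C(C)=C\C)C[C@@H](OC(=O)/C(C)=C\C)C(C)(C)[C@H]3[C@@H]1[C@H](C)CC(=O)[C@@H]23 | target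

Total step count: 14
Longest linear sequence: 14

The three steps most likely to fail are, in this order, step 8, step 6 and step 9.

Risk at step 8 (the key step): the radical stage may end in simple reduction of the isopropenyl group or in attack at the carbonyl-bearing alkyne carbon, and the mesylate may be lost by elimination before C10 reaches C4. Fallback for step 8: it sets out from 10 and closes the cyclobutane first. The amide enolate, which alkylates only on carbon (LiN(i-Pr)2, THF, −78 → 0 °C), displaces the mesylate to give N,N,6-trimethyl-7-(prop-1-en-2-yl)spiro[bicyclo[3.1.1]heptane-2,2'-[1,3]dioxolane]-6-carboxamide F1. The epimer with the amide carbon turned toward the isopropenyl-bearing bridge is separated and carried on. The amide is converted as in step 7, through 1-[6-methyl-7-(prop-1-en-2-yl)spiro[bicyclo[3.1.1]heptane-2,2'-[1,3]dioxolan]-6-yl]-3-(trimethylsilyl)prop-2-yn-1-one F2, into 1-[6-methyl-7-(prop-1-en-2-yl)spiro[bicyclo[3.1.1]heptane-2,2'-[1,3]dioxolan]-6-yl]prop-2-yn-1-one F3. Fe(acac)3 and PhSiH3 (EtOH, 60 °C) then close the seven-membered ring inside the rigid bicycle, where the C6 radical and the alkyne sit on neighbouring one-carbon bridges, and the sequence returns to the route at 14.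

Risk at step 6: the dehydration may run toward the ring and give the tetrasubstituted isopropylidene isomer, or the tertiary cation may rearrange. Fallback for step 6: it sets out from 9, now isolated, and keeps the tertiary alcohol. The ynone is made as in step 7 with one further equivalent of the acetylide, through (6R,7R,8R)-7-(2-hydroxypropan-2-yl)-6-[3-oxo-5-(trimethylsilyl)pent-4-yn-2-yl]-1,4-dioxaspiro[4.5]decan-8-yl methanesulfonate F4, to give (6R,7R,8R)-7-(2-hydroxypropan-2-yl)-6-(3-oxopent-4-yn-2-yl)-1,4-dioxaspiro[4.5]decan-8-yl methanesulfonate F5. The tertiary C–O bond is then cleaved to the same C6 radical by titanium-catalysed dehydroxylative radical generation (Cp*TiCl3, Zn, Et3SiCl, THF, 25 °C). Its 7-endo-dig closure rejoins the route at 13, which is treated with KN(SiMe3)2 as in step 8.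

Risk at step 9: boryl-copper addition next to the quaternary C6 may be slow, and the two faces of the nearly mirror-symmetric enone may be poorly distinguished. Fallback for step 9: it sets out from 14 and uses catalyst-controlled nucleophilic epoxidation (La(Oi-Pr)3, BINOL, Ph3AsO, cumene hydroperoxide, THF; ligand enantiomer chosen for 7S,8S) to give 7,8-epoxy-3-demethyllongipinane-1,9-dione 1-(ethylene acetal) F6, with the oxygen on the face turned toward C4. Reductive opening of the epoxide at C8 with SmI2 (THF/MeOH, −78 °C) returns to the route at 16.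

Further compounds
F1 | step 8 | N,N,6-trimethyl-7-(prop-1-en-2-yl)spiro[bicyclo[3.1.1]heptane-2,2'-[1,3]dioxolane]-6-carboxamide | CN(C)C(=O)[C@]1(C)[C@H]2CCC3(OCCO3)[C@@H]1[C@H]2C(C)=C
F2 | step 8 | 1-[6-methyl-7-(prop-1-en-2-yl)spiro[bicyclo[3.1.1]heptane-2,2'-[1,3]dioxolan]-6-yl]-3-(trimethylsilyl)prop-2-yn-1-one | C[Si](C)(C)C#CC(=O)[C@]1(C)[C@H]2CCC3(OCCO3)[C@@H]1[C@H]2C(C)=C
F3 | step 8 | 1-[6-methyl-7-(prop-1-en-2-yl)spiro[bicyclo[3.1.1]heptane-2,2'-[1,3]dioxolan]-6-yl]prop-2-yn-1-one | C#CC(=O)[C@]1(C)[C@H]2CCC3(OCCO3)[C@@H]1[C@H]2C(C)=C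
F4 | step 6 | (6R,7R,8R)-7-(2-hydroxypropan-2-yl)-6-[3-oxo-5-(trimethylsilyl)pent-4-yn-2-yl]-1,4-dioxaspiro[4.5]decan-8-yl methanesulfonate | CC(C(=O)C#C[Si](C)(C)C)[C@H]1[C@@H](C(C)(C)O)[C@H](OS(C)(=O)=O)CCC12OCCO2
F5 | step 6 | (6R,7R,8R)-7-(2-hydroxypropan-2-yl)-6-(3-oxopent-4-yn-2-yl)-1,4-dioxaspiro[4.5]decan-8-yl methanesulfonate | CC(C(=O)C#C)[C@H]1[C@@H](C(C)(C)O)[C@H](OS(C)(=O)=O)CCC12OCCO2
F6 | step 9 | 7,8-epoxy-3-demethyllongipinane-1,9-dione 1-(ethylene acetal) | C[C@@]12C(=O)[C@H]3O[C@H]3C(C)(C)[C@H]4[C@@H]1CCC5(OCCO5)[C@@H]24
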